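## Retrosynthetic overview
1. The quinone is unveiled last. The target comes from a tri-O-benzyl (3S)-isoflavan by hydrogenolysis, then oxidation of the ring B hydroquinone only.
2. Ring C is the only ring that must be built, and it is closed last. One stereospecific cationic 1,2-aryl shift (phenonium ion) with Friedel–Crafts closure makes both C3–C1' and C4–C4a from an acyclic (S)-1-aryloxy-3-arylpropan-2-ol.
3. That alcohol comes from a ring B arylmagnesium bromide, (S)-epichlorohydrin (C2–C3–C4 and the stereocentre) and a ring A phenol.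
4. Rings A and B are the same piece, 2,3-dimethoxyhydroquinone. It comes from veratrole by double ortho-lithiation/hydroxylation, and veratrole comes from catechol.

Assumption: the [C@H] centre of the given SMILES is C3 of the chroman and reads as (S); this is the configuration made.

## Route

Step 1
Reactants: 1 catechol
Product: 2 1,2-dimethoxybenzene (veratrole)
Conditions: MeI (2.5 equiv), K2CO3, acetone, reflux
Reagents that add atoms: iodomethane, CI
Why: Double Williamson O-methylation of the two acidic phenols is clean under K2CO3 in acetone because C-alkylation does not compete; no stereocentre is involved.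

Step 2
Reactants: 2 1,2-dimethoxybenzene
Product: 5 2,3-dimethoxybenzene-1,4-diol, via 3,6-dilithioveratrole 3 (not isolated), via bis(dimethyl boronate) 4 (not isolated)
Conditions: n-BuLi (3 equiv), TMEDA, Et2O, 0 °C to reflux; B(OMe)3, −78 °C to rt; AcOH, 30% H2O2, 0 °C to rt (work-up under N2)
Reagents that add atoms: n-butyllithium, [Li]CCCC (lithium only in 3); trimethyl borate, COB(OC)OC (boron only in 4); hydrogen peroxide, OO (the two new oxygen atoms of 5)
Why: In this double directed ortho-metalation each methoxy group steers one lithium to its free ortho position (C3 and C6), and ipso oxidation of the two C–B bonds then places the new oxygens para to each other; no stereocentre is involved.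

Step 3
Reactants: 5 2,3-dimethoxybenzene-1,4-diol
Product: 7 1,4-bis(benzyloxy)-5-bromo-2,3-dimethoxybenzene, via dibenzyl ether 6 (not isolated)
Conditions: BnBr (2.2 equiv), K2CO3, MeCN, reflux, N2; then NBS (1.0 equiv), 0 °C, dark
Reagents that add atoms: benzyl bromide, BrCc1ccccc1; N-bromosuccinimide, O=C1CCC(=O)N1Br
Why: Williamson benzylation is followed in the same pot by electrophilic aromatic bromination, and only one monobromide can form because the two open positions of 6 are equivalent, the first bromine slows a second attack and the unactivated benzyl rings stay untouched.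

Step 4
Reactants: 7 1,4-bis(benzyloxy)-5-bromo-2,3-dimethoxybenzene; 8 (S)-epichlorohydrin
Product: 10 (2S)-1-[2,5-bis(benzyloxy)-3,4-dimethoxyphenyl]-3-chloropropan-2-ol, via arylmagnesium bromide 9 (not isolated)
Conditions: Mg turnings, THF, reflux; then CuI (10 mol %), 8 (1.2 equiv), −30 to 0 °C
Reagents that add atoms: magnesium, [Mg] (only in 9)
Why: Grignard formation is followed by copper-catalysed SN2 opening of the epoxide at its unsubstituted carbon, which is faster than attack at C–Cl and leaves the C–O stereocentre of 8 untouched, so (S) is carried into 10.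

Step 5
Reactants: 10 (2S)-1-[2,5-bis(benzyloxy)-3,4-dimethoxyphenyl]-3-chloropropan-2-ol; 5 2,3-dimethoxybenzene-1,4-diol
Product: 13 (2S)-1-[4-(benzyloxy)-2,3-dimethoxyphenoxy]-3-[2,5-bis(benzyloxy)-3,4-dimethoxyphenyl]propan-2-ol, via (S)-epoxide 11 (not isolated), via monophenol 12 (not isolated)
Conditions: 5 (3 equiv), K2CO3 (8 equiv), DMF, 80 °C, Ar; then BnBr (6 equiv), 40 °C
Reagents that add atoms: benzyl bromide, BrCc1ccccc1
Why: Intramolecular Williamson closure gives epoxide 11, the phenoxide of symmetric 5 opens it at the terminal carbon (excess 5 enforces mono-alkylation and either OH gives the same product), and BnBr with K2CO3 caps the remaining phenol but not the secondary alcohol; the stereocentre is never a reaction site and stays (S), and surplus 5 ends as 6 for reuse in step 3.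

Step 6
Reactants: 13 (2S)-1-[4-(benzyloxy)-2,3-dimethoxyphenoxy]-3-[2,5-bis(benzyloxy)-3,4-dimethoxyphenyl]propan-2-ol
Product: 16 (3S)-6-(benzyloxy)-3-[2,5-bis(benzyloxy)-3,4-dimethoxyphenyl]-7,8-dimethoxychromane, via secondary triflate 14 (not isolated), via phenonium triflate 15 (not isolated)
Conditions: Tf2O (1.1 equiv), 2,6-di-tert-butyl-4-methylpyridine (2.5 equiv), CH2Cl2, −78 °C; then (CF3)2CHOH (20 vol %), −78 to 0 °C
Reagents that add atoms: trifluoromethanesulfonic anhydride, O=S(=O)(OS(=O)(=O)C(F)(F)F)C(F)(F)F (only in 14 and 15)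
Why: Proposed new method: this is a dehydrative phenonium-relay cyclisation in which secondary triflate 14, whose unassisted ionisation and SN2 displacement are held back by the β-aryloxy dipole, ionises only with backside participation of the ipso carbon of ring B (activated by its ortho-OBn and para-OMe groups), so the carbinol carbon is cleanly inverted and becomes the C3–C1' bond of spirocyclopropyl cation 15; the tethered ring A carbon ortho to O1 and para to the later 7-OMe then opens 15 at the unhindered CH2 terminus (six-membered closure, the mode tethered arenes also follow with aryl glycidyl ethers on the way to chroman-3-ols) and the hindered pyridine takes the proton, which completes the 1,2-aryl shift from C4 to C3, forms ring C and turns (2S)-13 into (3S)-16, while return of triflate to either carbon of 15 only gives a triflate that re-enters the same ion; the closest known reaction types are solvolytic 1,2-aryl migration through phenonium ions, intermolecular Friedel–Crafts capture of phenonium ions in (CF3)2CHOH and endo-selective epoxide–arene cyclisation.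

Step 7
Reactants: 16 (3S)-6-(benzyloxy)-3-[2,5-bis(benzyloxy)-3,4-dimethoxyphenyl]-7,8-dimethoxychromane
Product: 18 5-[(3S)-6-hydroxy-7,8-dimethoxy-3,4-dihydro-2H-chromen-3-yl]-2,3-dimethoxycyclohexa-2,5-diene-1,4-dione (target), via triol 17 (not isolated)
Conditions: H2 (1 atm), 10% Pd/C, EtOAc/EtOH, rt; filter under Ar; then Ag2O (1.05 equiv), 0 °C, 15 min
Reagents that add atoms: none
Why: Catalytic hydrogenolysis cleaves only the three benzylic C–O bonds, and one equivalent of Ag2O then follows the two-electron, two-proton path open only to the para-dihydroxy ring B (a ubiquinol-type hydroquinone that also reduces back any ring A phenoxyl radical), so the 6-OH para-alkoxyphenol survives and the (3S) centre is kept because neither stage is basic.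

## Compound list
1 | catechol (benzene-1,2-diol) | Oc1ccccc1O | starting material
2 | 1,2-dimethoxybenzene (veratrole) | COc1ccccc1OC | intermediate
3 | 3,6-dilithio-1,2-dimethoxybenzene (not isolated) | [Li]c1ccc([Li])c(OC)c1OC | intermediate
4 | tetramethyl (2,3-dimethoxy-1,4-phenylene)diboronate (not isolated) | COB(OC)c1ccc(B(OC)OC)c(OC)c1OC | intermediate
5 | 2,3-dimethoxybenzene-1,4-diol | COc1c(O)ccc(O)c1OC | intermediate
6 | 1,4-bis(benzyloxy)-2,3-dimethoxybenzene (not isolated) | COc1c(OCc2ccccc2)ccc(OCc2ccccc2)c1OC | intermediate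
7 | 1,4-bis(benzyloxy)-5-bromo-2,3-dimethoxybenzene | COc1c(OC)c(OCc2ccccc2)c(Br)cc1OCc1ccccc1 | intermediate
8 | (S)-epichlorohydrin, (2S)-2-(chloromethyl)oxirane | ClC[C@@H]1CO1 | starting material
9 | [2,5-bis(benzyloxy)-3,4-dimethoxyphenyl]magnesium bromide (not isolated) | COc1c(OC)c(OCc2ccccc2)c([Mg]Br)cc1OCc1ccccc1 | intermediate
10 | (2S)-1-[2,5-bis(benzyloxy)-3,4-dimethoxyphenyl]-3-chloropropan-2-ol | ClC[C@@H](O)Cc1cc(OCc2ccccc2)c(OC)c(OC)c1OCc1ccccc1 | intermediate
11 | (2S)-2-[2,5-bis(benzyloxy)-3,4-dimethoxybenzyl]oxirane (not isolated) | C1O[C@H]1Cc1cc(OCc2ccccc2)c(OC)c(OC)c1OCc1ccccc1 | intermediate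
12 | 4-{(2S)-3-[2,5-bis(benzyloxy)-3,4-dimethoxyphenyl]-2-hydroxypropoxy}-2,3-dimethoxyphenol (not isolated) | COc1c(O)ccc(OC[C@@H](O)Cc2cc(OCc3ccccc3)c(OC)c(OC)c2OCc2ccccc2)c1OC | intermediate
13 | (2S)-1-[4-(benzyloxy)-2,3-dimethoxyphenoxy]-3-[2,5-bis(benzyloxy)-3,4-dimethoxyphenyl]propan-2-ol | COc1c(OCc2ccccc2)ccc(OC[C@@H](O)Cc2cc(OCc3ccccc3)c(OC)c(OC)c2OCc2ccccc2)c1OC | intermediate
14 | (2S)-1-[4-(benzyloxy)-2,3-dimethoxyphenoxy]-3-[2,5-bis(benzyloxy)-3,4-dimethoxyphenyl]propan-2-yl trifluoromethanesulfonate (not isolated) | COc1c(OCc2ccccc2)ccc(OC[C@@H](OS(=O)(=O)C(F)(F)F)Cc2cc(OCc3ccccc3)c(OC)c(OC)c2OCc2ccccc2)c1OC | intermediate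
15 | phenonium (spiro[2.5]octadienyl) cation of ring B bridging C3 and C4, (S) at the substituted cyclopropane carbon, spiro carbon not defined, drawn as the para-methoxy oxocarbenium form, triflate salt (not isolated) | COc1c(OCc2ccccc2)ccc(OC[C@H]2CC23C=C(OCc4ccccc4)C(=[O+]C)C(OC)=C3OCc3ccccc3)c1OC.[O-]S(=O)(=O)C(F)(F)F | intermediate
16 | (3S)-6-(benzyloxy)-3-[2,5-bis(benzyloxy)-3,4-dimethoxyphenyl]-7,8-dimethoxychromane | COc1c(OC)c(OCc2ccccc2)c([C@H]2COc3c(cc(OCc4ccccc4)c(OC)c3OC)C2)cc1OCc1ccccc1 | intermediate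
17 | 5-[(3S)-6-hydroxy-7,8-dimethoxychroman-3-yl]-2,3-dimethoxybenzene-1,4-diol (not isolated) | COc1c(OC)c(O)c([C@H]2COc3c(cc(O)c(OC)c3OC)C2)cc1O | intermediate
18 | 5-[(3S)-6-hydroxy-7,8-dimethoxy-3,4-dihydro-2H-chromen-3-yl]-2,3-dimethoxycyclohexa-2,5-diene-1,4-dione | COC1=C(OC)C(=O)C([C@H]2COc3c(cc(O)c(OC)c3OC)C2)=CC1=O | target

## Step count and risks
Total step count: 7. Longest linear sequence: 7 (1 → 2 → 5 → 7 → 10 → 13 → 16 → 18; compound 5 enters a second time in step 5).

**Most likely to fail, first: step 6, the proposed cascade.**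
- The 2'-OBn oxygen may attack C3 with loss of benzyl and give a dihydrobenzofuran.
- Ring A may close at C3 and form a five-membered ring.
- A hydride shift may lead to a 4-arylchroman.

The fallback uses only known reaction types and keeps a 1,2-aryl shift, moved to the flavanone stage. It sets out from 7 and 5 and comes back to the route at 17.
- Grignard reagent 9 from 7 is formylated with DMF to 2,5-bis(benzyloxy)-3,4-dimethoxybenzaldehyde F1.
- Compound 5 is C-acetylated (AcOH, BF3·OEt2, 90 °C) to 1-(2,5-dihydroxy-3,4-dimethoxyphenyl)ethanone F2.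
- The non-chelated 5-OH of F2 is benzylated (BnBr, K2CO3, acetone) to 1-[5-(benzyloxy)-2-hydroxy-3,4-dimethoxyphenyl]ethanone F3.
- Claisen–Schmidt condensation of F3 with F1 (KOH, EtOH) gives the (E)-2'-hydroxychalcone F4.
- NaOAc in refluxing EtOH closes F4 to the racemic flavanone F5.
- PhI(OH)OTs in MeCN brings about the known oxidative aryl migration from C2 to C3 and gives the isoflavone F6.
- Asymmetric transfer hydrogenation with RuCl(p-cymene)[(S,S)-TsDPEN] in HCO2H/Et3N first reduces the enone to the racemising isoflavanone F7.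
- The same catalyst then resolves F7 dynamically to the cis-(3S,4S)-isoflavan-4-ol F8.
- H2 and Pd/C in EtOH/AcOH remove the three benzyl groups and the benzylic 4-OH to give 17, which is oxidised with Ag2O as in step 7.

**Second: step 2.** The second lithiation may stay incomplete and give mixtures of mono- and diol, and 5 is sensitive to air. The fallback sets out from 2 and comes back at 5. It brings in the second oxygen by phenol oxidation and not by a second metalation.
- Mono-lithiation (n-BuLi 1.1 equiv, THF, 0 °C), B(OMe)3 and H2O2 give 2,3-dimethoxyphenol F9.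
- Oxidation para to the hydroxyl group with (KSO3)2NO (Teuber reaction), or with O2 and Co(salen) in DMF, gives 2,3-dimethoxy-1,4-benzoquinone F10.
- Aqueous Na2S2O4 reduces F10 to 5.

**Third: step 5.** Hot basic DMF may oxidise the hydroquinone, and double alkylation of 5 may compete. The fallback sets out from 5 and 9 and comes back at 13. It reverses the order of fragment union, with the C–O bond made first on a phenol that is already differentiated and the C–C bond second.
- Compound 5 is mono-benzylated (BnBr 1.0 equiv, K2CO3, acetone) to 4-(benzyloxy)-2,3-dimethoxyphenol F11. The dibenzyl ether 6 formed alongside goes to the bromination of step 3.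
- Mitsunobu etherification with bought (R)-glycidol (OC[C@@H]1CO1; PPh3, DIAD, THF) gives (2S)-2-{[4-(benzyloxy)-2,3-dimethoxyphenoxy]methyl}oxirane F12 without touching the stereocentre.
- Grignard reagent 9 with CuI (10 mol %) opens F12 at its terminal carbon to give 13.

## Further compounds
F1 | step 6 | 2,5-bis(benzyloxy)-3,4-dimethoxybenzaldehyde | COc1c(OC)c(OCc2ccccc2)c(C=O)cc1OCc1ccccc1
F2 | step 6 | 1-(2,5-dihydroxy-3,4-dimethoxyphenyl)ethanone | CC(=O)c1cc(O)c(OC)c(OC)c1O
F3 | step 6 | 1-[5-(benzyloxy)-2-hydroxy-3,4-dimethoxyphenyl]ethanone | CC(=O)c1cc(OCc2ccccc2)c(OC)c(OC)c1O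
F4 | step 6 | (E)-1-[5-(benzyloxy)-2-hydroxy-3,4-dimethoxyphenyl]-3-[2,5-bis(benzyloxy)-3,4-dimethoxyphenyl]prop-2-en-1-one | COc1c(OC)c(OCc2ccccc2)c(/C=C/C(=O)c2cc(OCc3ccccc3)c(OC)c(OC)c2O)cc1OCc1ccccc1
F5 | step 6 | racemic 6-(benzyloxy)-2-[2,5-bis(benzyloxy)-3,4-dimethoxyphenyl]-7,8-dimethoxychroman-4-one | COc1c(OC)c(OCc2ccccc2)c(C2CC(=O)c3cc(OCc4ccccc4)c(OC)c(OC)c3O2)cc1OCc1ccccc1
F6 | step 6 | 6-(benzyloxy)-3-[2,5-bis(benzyloxy)-3,4-dimethoxyphenyl]-7,8-dimethoxy-4H-chromen-4-one | COc1c(OC)c(OCc2ccccc2)c(-c2coc3c(OC)c(OC)c(OCc4ccccc4)cc3c2=O)cc1OCc1ccccc1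
F7 | step 6 | racemising 6-(benzyloxy)-3-[2,5-bis(benzyloxy)-3,4-dimethoxyphenyl]-7,8-dimethoxychroman-4-one | COc1c(OC)c(OCc2ccccc2)c(C2COc3c(OC)c(OC)c(OCc4ccccc4)cc3C2=O)cc1OCc1ccccc1
F8 | step 6 | (3S,4S)-6-(benzyloxy)-3-[2,5-bis(benzyloxy)-3,4-dimethoxyphenyl]-7,8-dimethoxychroman-4-ol (cis) | COc1c(OC)c(OCc2ccccc2)c([C@H]2COc3c(cc(OCc4ccccc4)c(OC)c3OC)[C@H]2O)cc1OCc1ccccc1
F9 | step 2 | 2,3-dimethoxyphenol | COc1cccc(O)c1OC
F10 | step 2 | 2,3-dimethoxy-1,4-benzoquinone | COC1=C(OC)C(=O)C=CC1=O
F11 | step 5 | 4-(benzyloxy)-2,3-dimethoxyphenol | COc1c(O)ccc(OCc2ccccc2)c1OC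
F12 | step 5 | (2S)-2-{[4-(benzyloxy)-2,3-dimethoxyphenoxy]methyl}oxirane | COc1c(OCc2ccccc2)ccc(OC[C@@H]2CO2)c1OC
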